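The chain is numbered C1 (CH2 on the 3,4-dihydroxy-5-methoxyphenyl ring) to C7 (CH2 on the guaiacyl ring). The plan exploits the 1,3-related oxygens at C3 (ketone) and C5 (hydroxyl) together with the benzylic carbon C7 on the guaiacyl ring: they are folded into an all-cis 2-aryltetrahydropyran-4-ol whose ring oxygen is the C3 oxygen. A Prins cyclisation of an (R)-homoallylic alcohol (C1–C6, catechol as bis-benzyl ether) with vanillin acetate (C7) forms C6–C7, O–C7 and C5–O, closes the ring and relays the C3 configuration to C5 in one operation. Benzylation, reductive cleavage of the benzylic C7–O bond, oxidation at C3 and hydrogenolysis complete the synthesis.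

Key step: step 6

Remark: (−)-Ipc2BOMe denotes (−)-B-methoxydiisopinocampheylborane, the enantiomer made from (+)-α-pinene; the chain numbering C1–C7 defined above is used throughout.

Step 1
Reactants: 1 3,4-dihydroxy-5-methoxybenzaldehyde (5-hydroxyvanillin)
Product: 2 3,4-bis(benzyloxy)-5-methoxybenzaldehyde
Conditions: BnBr (2.3 equiv), K2CO3, DMF, 60 °C
Reagents that add atoms: benzyl bromide, BrCc1ccccc1
Why: Williamson ether synthesis on both phenoxides, with benzyl chosen because it should survive every later step and leave in the final hydrogenolysis.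

Step 2
Reactants: 2 3,4-bis(benzyloxy)-5-methoxybenzaldehyde; 3 methyl (triphenylphosphoranylidene)acetate
Product: 4 methyl (E)-3-[3,4-bis(benzyloxy)-5-methoxyphenyl]prop-2-enoate
Conditions: toluene, 90 °C
Reagents that add atoms: none
Why: Wittig olefination with a stabilised ylide, which should give the E enoate (the geometry is erased in the next step).

Step 3
Reactants: 4 methyl (E)-3-[3,4-bis(benzyloxy)-5-methoxyphenyl]prop-2-enoate
Product: 5 methyl 3-[3,4-bis(benzyloxy)-5-methoxyphenyl]propanoate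
Conditions: NiCl2·6H2O (0.2 equiv), NaBH4, MeOH/THF, 0 °C
Reagents that add atoms: none
Why: Conjugate reduction by nickel boride formed in the flask should saturate the cinnamate double bond at 0 °C without hydrogenolysis of the aryl benzyl ethers or reduction of the ester.

Step 4
Reactants: 5 methyl 3-[3,4-bis(benzyloxy)-5-methoxyphenyl]propanoate
Product: 6 3-[3,4-bis(benzyloxy)-5-methoxyphenyl]propanal
Conditions: iBu2AlH (1.05 equiv), CH2Cl2, −78 °C; MeOH, then aq. KNaC4H4O6
Reagents that add atoms: none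
Why: Partial reduction of the ester, in which the tetrahedral aluminium hemiacetal is stable at −78 °C and releases the aldehyde only on work-up.

Step 5
Reactants: 6 3-[3,4-bis(benzyloxy)-5-methoxyphenyl]propanal; 7 allylmagnesium bromide
Product: 9 (3R)-1-[3,4-bis(benzyloxy)-5-methoxyphenyl]hex-5-en-3-ol, via borinate ester 8 (not isolated)
Conditions: (−)-Ipc2BOMe, 7, Et2O, −78 °C to rt; 6, −78 °C; then 3 M NaOH, 30% H2O2, rt
Reagents that add atoms: none
Why: Brown allylboration through a closed chair (Zimmerman–Traxler) transition state, in which the isopinocampheyl groups derived from (+)-α-pinene steer the allyl group to the Si face of the unbranched aldehyde and so should set C3 as R.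

Step 6
Reactants: 9 (3R)-1-[3,4-bis(benzyloxy)-5-methoxyphenyl]hex-5-en-3-ol; 10 4-formyl-2-methoxyphenyl acetate (vanillin acetate)
Product: 12 (2R,4S,6R)-6-{2-[3,4-bis(benzyloxy)-5-methoxyphenyl]ethyl}-2-(4-hydroxy-3-methoxyphenyl)tetrahydropyran-4-ol, via tetrahydropyranyl trifluoroacetate 11 (not isolated)
Conditions: 10 (1.2 equiv), CF3CO2H (15 equiv), CH2Cl2, 0 °C to rt; then K2CO3 (0.3 equiv), MeOH, rt
Reagents that add atoms: trifluoroacetic acid, OC(=O)C(F)(F)F
Why: Prins cyclisation: acid-promoted condensation of 9 with 10 gives the aryl-conjugated (E)-oxocarbenium ion at C7, the terminal alkene carbon C6 attacks it, and the secondary tetrahydropyranyl cation at C5 is captured by trifluoroacetate; the mild methanolysis that follows frees the C5 hydroxyl and the phenol together. The closest known reaction type is the trifluoroacetic acid Prins cyclisation of homoallylic alcohols with aromatic aldehydes, which gives all-cis 2,6-disubstituted tetrahydropyran-4-ols. The tetrahydropyran closes in a 6-endo-trig mode with respect to the alkene through a chair transition state. C7 is set by that chair, in which the aryl group and the C3 side chain are both equatorial, and C5 is set by equatorial capture of the cation, so the existing R centre at C3 controls both and the ring should be all-cis (2R,4S,6R), which corresponds to R at C5 of the target. The selectivity needed is faithful transfer of the C3 configuration without exchange of the aldehyde component: the oxocarbenium ion is already the conjugated and more stable isomer, so a 2-oxonia-Cope shift is uphill, and the electron-poor acetoxy substituent keeps the aryl group from supporting benzylic ionisation, which is the usual cause of scrambling with electron-rich aryl groups. C7 ends as CH2, so its configuration is of no consequence.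

Step 7
Reactants: 12 (2R,4S,6R)-6-{2-[3,4-bis(benzyloxy)-5-methoxyphenyl]ethyl}-2-(4-hydroxy-3-methoxyphenyl)tetrahydropyran-4-ol
Product: 13 (2R,4S,6R)-4-(benzyloxy)-2-[4-(benzyloxy)-3-methoxyphenyl]-6-{2-[3,4-bis(benzyloxy)-5-methoxyphenyl]ethyl}tetrahydropyran
Conditions: NaH (2.5 equiv), BnBr (2.4 equiv), Bu4NI (cat.), THF/DMF, 0 °C to rt
Reagents that add atoms: benzyl bromide, BrCc1ccccc1
Why: Williamson etherification of the phenoxide and of the secondary alkoxide, which caps the C5 oxygen with a group that should survive the next two steps and leave in the final hydrogenolysis, while the new aryl benzyl ether restores the electron-rich ring needed in step 8.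

Step 8
Reactants: 13 (2R,4S,6R)-4-(benzyloxy)-2-[4-(benzyloxy)-3-methoxyphenyl]-6-{2-[3,4-bis(benzyloxy)-5-methoxyphenyl]ethyl}tetrahydropyran
Product: 14 (3R,5R)-5-(benzyloxy)-7-[4-(benzyloxy)-3-methoxyphenyl]-1-[3,4-bis(benzyloxy)-5-methoxyphenyl]heptan-3-ol
Conditions: Et3SiH (5 equiv), BF3·OEt2 (2 equiv), CH2Cl2, −78 to −20 °C; then aq. NaHCO3
Reagents that add atoms: none
Why: Ionic hydrogenation, in which BF3 activates the ring oxygen, the C7–O bond ionises because the p-benzyloxyphenyl group stabilises the benzylic cation, and Et3SiH reduces that cation to CH2, whereas the unactivated benzyl ethers and the centres at C3 and C5 should stay untouched.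

Step 9
Reactants: 14 (3R,5R)-5-(benzyloxy)-7-[4-(benzyloxy)-3-methoxyphenyl]-1-[3,4-bis(benzyloxy)-5-methoxyphenyl]heptan-3-ol
Product: 15 (5R)-5-(benzyloxy)-7-[4-(benzyloxy)-3-methoxyphenyl]-1-[3,4-bis(benzyloxy)-5-methoxyphenyl]heptan-3-one
Conditions: Dess–Martin periodinane, CH2Cl2, 0 °C to rt
Reagents that add atoms: none
Why: Dess–Martin oxidation of the only free hydroxyl under base-free conditions, which should avoid β-elimination of the C5 benzyloxy group.

Step 10
Reactants: 15 (5R)-5-(benzyloxy)-7-[4-(benzyloxy)-3-methoxyphenyl]-1-[3,4-bis(benzyloxy)-5-methoxyphenyl]heptan-3-one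
Product: 16 (5R)-1-(3,4-dihydroxy-5-methoxyphenyl)-5-hydroxy-7-(4-hydroxy-3-methoxyphenyl)heptan-3-one
Conditions: H2 (1 atm), Pd(OH)2/C, EtOAc/MeOH, rt
Reagents that add atoms: none
Why: Palladium-catalysed hydrogenolysis should cleave the three aryl benzyl ethers and the secondary alkyl benzyl ether in one neutral operation without reducing the dialkyl ketone or disturbing C5, so the (5R)-β-hydroxy ketone is released directly.

Compound list
1 | 3,4-dihydroxy-5-methoxybenzaldehyde (5-hydroxyvanillin) | COc1cc(C=O)cc(O)c1O | starting material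
2 | 3,4-bis(benzyloxy)-5-methoxybenzaldehyde | COc1cc(C=O)cc(OCc2ccccc2)c1OCc1ccccc1 | intermediate
3 | methyl (triphenylphosphoranylidene)acetate | COC(=O)C=P(c1ccccc1)(c1ccccc1)c1ccccc1 | starting material
4 | methyl (E)-3-[3,4-bis(benzyloxy)-5-methoxyphenyl]prop-2-enoate | COC(=O)/C=C/c1cc(OC)c(OCc2ccccc2)c(OCc2ccccc2)c1 | intermediate
5 | methyl 3-[3,4-bis(benzyloxy)-5-methoxyphenyl]propanoate | COC(=O)CCc1cc(OC)c(OCc2ccccc2)c(OCc2ccccc2)c1 | intermediate
6 | 3-[3,4-bis(benzyloxy)-5-methoxyphenyl]propanal | O=CCCc1cc(OC)c(OCc2ccccc2)c(OCc2ccccc2)c1 | intermediate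
7 | allylmagnesium bromide | C=CC[Mg]Br | starting material
8 | (3R)-1-[3,4-bis(benzyloxy)-5-methoxyphenyl]hex-5-en-3-yl diisopinocampheylborinate | C=CC[C@@H](CCc1cc(OC)c(OCc2ccccc2)c(OCc2ccccc2)c1)OB([C@@H]1C[C@@H]2C[C@H]([C@H]1C)C2(C)C)[C@@H]1C[C@@H]2C[C@H]([C@H]1C)C2(C)C | intermediate
9 | (3R)-1-[3,4-bis(benzyloxy)-5-methoxyphenyl]hex-5-en-3-ol | C=CC[C@H](O)CCc1cc(OC)c(OCc2ccccc2)c(OCc2ccccc2)c1 | intermediate
10 | 4-formyl-2-methoxyphenyl acetate (vanillin acetate) | COc1cc(C=O)ccc1OC(C)=O | starting material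
11 | (2R,4S,6R)-2-(4-acetoxy-3-methoxyphenyl)-6-{2-[3,4-bis(benzyloxy)-5-methoxyphenyl]ethyl}tetrahydropyran-4-yl trifluoroacetate (all-cis) | O=C(O[C@H]1C[C@@H](CCc2cc(OC)c(OCc3ccccc3)c(OCc3ccccc3)c2)O[C@@H](c2ccc(OC(C)=O)c(OC)c2)C1)C(F)(F)F | intermediate
12 | (2R,4S,6R)-6-{2-[3,4-bis(benzyloxy)-5-methoxyphenyl]ethyl}-2-(4-hydroxy-3-methoxyphenyl)tetrahydropyran-4-ol (all-cis) | O[C@H]1C[C@@H](CCc2cc(OC)c(OCc3ccccc3)c(OCc3ccccc3)c2)O[C@@H](c2ccc(O)c(OC)c2)C1 | intermediate
13 | (2R,4S,6R)-4-(benzyloxy)-2-[4-(benzyloxy)-3-methoxyphenyl]-6-{2-[3,4-bis(benzyloxy)-5-methoxyphenyl]ethyl}tetrahydropyran (all-cis) | C(O[C@H]1C[C@@H](CCc2cc(OC)c(OCc3ccccc3)c(OCc3ccccc3)c2)O[C@@H](c2ccc(OCc3ccccc3)c(OC)c2)C1)c1ccccc1 | intermediate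
14 | (3R,5R)-5-(benzyloxy)-7-[4-(benzyloxy)-3-methoxyphenyl]-1-[3,4-bis(benzyloxy)-5-methoxyphenyl]heptan-3-ol | C(O[C@H](CCc1ccc(OCc2ccccc2)c(OC)c1)C[C@H](O)CCc1cc(OC)c(OCc2ccccc2)c(OCc2ccccc2)c1)c1ccccc1 | intermediate
15 | (5R)-5-(benzyloxy)-7-[4-(benzyloxy)-3-methoxyphenyl]-1-[3,4-bis(benzyloxy)-5-methoxyphenyl]heptan-3-one | C(O[C@H](CCc1ccc(OCc2ccccc2)c(OC)c1)CC(=O)CCc1cc(OC)c(OCc2ccccc2)c(OCc2ccccc2)c1)c1ccccc1 | intermediate
16 | (5R)-1-(3,4-dihydroxy-5-methoxyphenyl)-5-hydroxy-7-(4-hydroxy-3-methoxyphenyl)heptan-3-one (CNP0248502.1) | COc1cc(CC[C@@H](O)CC(=O)CCc2cc(O)c(O)c(OC)c2)ccc1O | target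

Total step count: 10 steps.
Longest linear sequence: 10 steps (1 to 16); compounds 3, 7 and 10 are purchased.

Steps most likely to fail

Step 6 (key step). What may go wrong: ring closure may be outrun by attack of the oxocarbenium ion on the electron-rich tri-oxygenated ring of 9. The aldehyde component may also be exchanged by hydrolysis after a 2-oxonia-Cope shift, which would erode the C3 and hence the C5 configuration, or benzyl ethers may be lost by slow acidolysis. The fallback is a stepwise (segment-coupling) entry to the same C7 cation that avoids free aldehyde and water. It sets out from 9. Steglich esterification with commercial 4-(benzyloxy)-3-methoxybenzoic acid (DCC, DMAP, CH2Cl2) should give (3R)-1-[3,4-bis(benzyloxy)-5-methoxyphenyl]hex-5-en-3-yl 4-(benzyloxy)-3-methoxybenzoate F1. Reductive acetylation (iBu2AlH, CH2Cl2, −78 °C, then Ac2O, pyridine, DMAP) should give the α-acetoxy ether F2. BF3·OEt2 and AcOH in CH2Cl2 at low temperature should ionise the acetate irreversibly, and Prins closure through the same chair is expected to give the all-cis tetrahydropyran-4-yl acetate F3. Methanolysis (K2CO3, MeOH) should give the all-cis 2-[4-(benzyloxy)-3-methoxyphenyl]tetrahydropyran-4-ol F4, and benzylation of its one hydroxyl under the conditions of step 7 comes back to the route at 13.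

Step 8. What may go wrong: the C7 cation may be diverted before hydride capture, by proton loss to a styrene, by alkylation of an electron-rich ring, or by internal hydride transfer from the benzylic CH2 of the C5 benzyl ether, which would unmask C5. The Lewis acid may also begin to cleave benzyl ethers before the ring opens. The fallback differentiates the two oxygens in an open chain and needs no benzylic C–O cleavage. It sets out from 9. Tsuji–Wacker oxidation (PdCl2, CuCl, O2, DMF/H2O) should give (4R)-6-[3,4-bis(benzyloxy)-5-methoxyphenyl]-4-hydroxyhexan-2-one F5. Alkylation of its dianion at the methyl terminus (LiN(iPr)2, 2.2 equiv, THF, −78 °C, then 4-(benzyloxy)-3-methoxybenzyl bromide) forms C6–C7 and should give (5R)-7-[3,4-bis(benzyloxy)-5-methoxyphenyl]-1-[4-(benzyloxy)-3-methoxyphenyl]-5-hydroxyheptan-3-one F6. Evans–Tishchenko reduction (SmI2 cat., PhCHO, THF, −10 °C) delivers hydride inside the metal-bound hemiacetal and should set C5 anti to C3, giving the (3R,5R) 3-benzoate with free C5 hydroxyl F7. Benzylation under acidic conditions (benzyl 2,2,2-trichloroacetimidate, TfOH cat., CH2Cl2, 0 °C) should give the 5-benzyl ether 3-benzoate F8, and methanolysis of the benzoate (K2CO3, MeOH) comes back to the route at 14.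

Step 4. What may go wrong: over-reduction past the aldehyde stage if the aluminium hemiacetal collapses before the quench, or incomplete conversion of the ester. The fallback sets out from 5. Full reduction with LiAlH4 (THF, 0 °C) should give 3-[3,4-bis(benzyloxy)-5-methoxyphenyl]propan-1-ol F9, and Dess–Martin oxidation of this alcohol (CH2Cl2, rt) comes back to the route at 6.

Further compounds
F1 | step 6 | (3R)-1-[3,4-bis(benzyloxy)-5-methoxyphenyl]hex-5-en-3-yl 4-(benzyloxy)-3-methoxybenzoate | C=CC[C@@H](CCc1cc(OC)c(OCc2ccccc2)c(OCc2ccccc2)c1)OC(=O)c1ccc(OCc2ccccc2)c(OC)c1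
F2 | step 6 | (3R)-3-{acetoxy[4-(benzyloxy)-3-methoxyphenyl]methoxy}-1-[3,4-bis(benzyloxy)-5-methoxyphenyl]hex-5-ene (both epimers at the acetal carbon) | C=CC[C@@H](CCc1cc(OC)c(OCc2ccccc2)c(OCc2ccccc2)c1)OC(OC(C)=O)c1ccc(OCc2ccccc2)c(OC)c1
F3 | step 6 | (2R,4S,6R)-2-[4-(benzyloxy)-3-methoxyphenyl]-6-{2-[3,4-bis(benzyloxy)-5-methoxyphenyl]ethyl}tetrahydropyran-4-yl acetate | CC(=O)O[C@H]1C[C@@H](CCc2cc(OC)c(OCc3ccccc3)c(OCc3ccccc3)c2)O[C@@H](c2ccc(OCc3ccccc3)c(OC)c2)C1
F4 | step 6 | (2R,4S,6R)-2-[4-(benzyloxy)-3-methoxyphenyl]-6-{2-[3,4-bis(benzyloxy)-5-methoxyphenyl]ethyl}tetrahydropyran-4-ol | O[C@H]1C[C@@H](CCc2cc(OC)c(OCc3ccccc3)c(OCc3ccccc3)c2)O[C@@H](c2ccc(OCc3ccccc3)c(OC)c2)C1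
F5 | step 8 | (4R)-6-[3,4-bis(benzyloxy)-5-methoxyphenyl]-4-hydroxyhexan-2-one | CC(=O)C[C@H](O)CCc1cc(OC)c(OCc2ccccc2)c(OCc2ccccc2)c1
F6 | step 8 | (5R)-7-[3,4-bis(benzyloxy)-5-methoxyphenyl]-1-[4-(benzyloxy)-3-methoxyphenyl]-5-hydroxyheptan-3-one | COc1cc(CCC(=O)C[C@H](O)CCc2cc(OC)c(OCc3ccccc3)c(OCc3ccccc3)c2)ccc1OCc1ccccc1
F7 | step 8 | (3R,5R)-1-[3,4-bis(benzyloxy)-5-methoxyphenyl]-7-[4-(benzyloxy)-3-methoxyphenyl]-5-hydroxyheptan-3-yl benzoate | O=C(O[C@H](CCc1cc(OC)c(OCc2ccccc2)c(OCc2ccccc2)c1)C[C@H](O)CCc1ccc(OCc2ccccc2)c(OC)c1)c1ccccc1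
F8 | step 8 | (3R,5R)-5-(benzyloxy)-7-[4-(benzyloxy)-3-methoxyphenyl]-1-[3,4-bis(benzyloxy)-5-methoxyphenyl]heptan-3-yl benzoate | O=C(O[C@H](CCc1cc(OC)c(OCc2ccccc2)c(OCc2ccccc2)c1)C[C@H](OCc1ccccc1)CCc1ccc(OCc2ccccc2)c(OC)c1)c1ccccc1
F9 | step 4 | 3-[3,4-bis(benzyloxy)-5-methoxyphenyl]propan-1-ol | OCCCc1cc(OC)c(OCc2ccccc2)c(OCc2ccccc2)c1
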